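In rings B and D, C3 is a methine that carries only aryl groups and sits next to C2, an O1–CH(4-hydroxyphenyl) carbon; each C2–C3 bond is cut to a diaryl carbene and an ArO–CH2Ar ether. The key step closes ring B: the carbene carbon, bonded to ring A and to C5 of ring C, inserts into the ortho benzylic ether C–H bond under a chiral dirhodium tetracarboxylate, which fixes C3; the enantiomeric catalyst has already closed ring D. The precursor is the hydrazone of a diaryl ketone with Br (placeholder for the Z-styryl arm) and the 4-methoxybenzyl ether on ring A. BBr3 then frees six phenols and makes both rings trans; a Suzuki coupling adds the Z-alkene.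

Key step: step 11

Ring labels: ring A is the benzo ring and ring B the dihydrofuran ring of the dihydrobenzofuran that carries the styryl arm; ring C is the benzo ring and ring D the dihydrofuran ring of the other one; each is numbered O1, C2, C3, C3a, C4 to C7, C7a. Rh2(R-PTAD)4 and Rh2(S-PTAD)4 are the two enantiomers of dirhodium tetrakis[(1-adamantyl)(N-phthalimido)acetate].

Assumption: the sense of induction of the Rh2(PTAD)4 enantiomers is assigned provisionally (R catalyst for the 3R centre of ring D, S catalyst for the 3S centre of ring B) and is to be confirmed on compound 16; if 16 proves to be the antipode, the two catalysts change places and nothing else changes.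

Step 1
Reactants: 1 5-bromo-2-hydroxy-3-methoxybenzaldehyde; 2 4-methoxybenzyl chloride
Product: 3 5-bromo-3-methoxy-2-[(4-methoxybenzyl)oxy]benzaldehyde
Conditions: K2CO3, KI (cat.), DMF, 60 °C
Reagents that add atoms: none
Why: Williamson etherification of the phenoxide with a reactive benzylic chloride, to which aldehyde and aryl bromide are inert; the new ArO–CH2Ar unit is the later insertion site of ring D.

Step 2
Reactants: 3 5-bromo-3-methoxy-2-[(4-methoxybenzyl)oxy]benzaldehyde; 4 1-bromo-3,5-dimethoxybenzene
Product: 6 rac-{5-bromo-3-methoxy-2-[(4-methoxybenzyl)oxy]phenyl}(3,5-dimethoxyphenyl)methanol, via 3,5-dimethoxyphenylmagnesium bromide 5 (not isolated)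
Conditions: 4, Mg, THF, 45 °C; then 3, THF, 0 °C; then H2O
Reagents that add atoms: none
Why: Grignard addition, in which the preformed arylmagnesium bromide adds to the aldehyde much faster than it can exchange with the aryl bromide of 3; the carbinol centre is left racemic because step 7 oxidises it.

Step 3
Reactants: 4 1-bromo-3,5-dimethoxybenzene
Product: 8 2-bromo-4,6-dimethoxybenzaldehyde, via aryl iminium chloride 7 (not isolated)
Conditions: POCl3, DMF, 0 to 90 °C; then H2O
Reagents that add atoms: N,N-dimethylformamide CN(C)C=O; water O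
Why: Vilsmeier–Haack formylation, in which the chloroiminium ion attacks C2 of 4 (next to Br, ortho to one methoxy group and para to the other), the pattern preferred by 1,3-dimethoxyarenes; the minor isomer formylated between the two methoxy groups would be removed by crystallisation.

Step 4
Reactants: 8 2-bromo-4,6-dimethoxybenzaldehyde
Product: 9 2-bromo-6-hydroxy-4-methoxybenzaldehyde
Conditions: BCl3, CH2Cl2, −78 to 0 °C; then H2O
Reagents that add atoms: none
Why: chelation-controlled Lewis acid demethylation, in which BCl3 bound to the aldehyde oxygen reaches only the ortho methyl ether through a six-membered chelate, so the para methoxy group and the bromide should stay.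

Step 5
Reactants: 9 2-bromo-6-hydroxy-4-methoxybenzaldehyde; 2 4-methoxybenzyl chloride
Product: 10 2-bromo-4-methoxy-6-[(4-methoxybenzyl)oxy]benzaldehyde
Conditions: K2CO3, KI (cat.), DMF, 60 °C
Reagents that add atoms: none
Why: Williamson etherification of the hydrogen-bonded ortho-hydroxy aldehyde under warm carbonate conditions; it installs the ArO–CH2Ar insertion site of ring B next to the future carbene carbon.

Step 6
Reactants: 6 rac-{5-bromo-3-methoxy-2-[(4-methoxybenzyl)oxy]phenyl}(3,5-dimethoxyphenyl)methanol; 10 2-bromo-4-methoxy-6-[(4-methoxybenzyl)oxy]benzaldehyde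
Product: 12 bis-carbinol {2-bromo-4-methoxy-6-[(4-methoxybenzyl)oxy]phenyl}{3-[(3,5-dimethoxyphenyl)(hydroxy)methyl]-5-methoxy-4-[(4-methoxybenzyl)oxy]phenyl}methanol (diastereomer mixture), via lithiated sodium alkoxide 11 (not isolated)
Conditions: 6, NaH, THF, 0 °C; t-BuLi (2 equiv), −78 °C; then 10, −78 to −20 °C; then H2O
Reagents that add atoms: none
Why: bromine–lithium exchange on the alkoxide-masked carbinol, then 1,2-addition of the aryllithium to the aldehyde, which at −78 °C should outrun exchange with the aryl bromide of 10; neither carbinol centre needs control because both are oxidised in step 7.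

Step 7
Reactants: 12 bis-carbinol (diastereomer mixture)
Product: 13 {2-bromo-4-methoxy-6-[(4-methoxybenzyl)oxy]phenyl}{3-(3,5-dimethoxybenzoyl)-5-methoxy-4-[(4-methoxybenzyl)oxy]phenyl}methanone
Conditions: Dess–Martin periodinane, CH2Cl2, rt
Reagents that add atoms: none
Why: Dess–Martin oxidation of both diaryl carbinols to ketones, tolerated by the benzyl ethers, methyl ethers and the bromide, which merges all diastereomers into one achiral diketone.

Step 8
Reactants: 13 diketone
Product: 14 {2-bromo-4-methoxy-6-[(4-methoxybenzyl)oxy]phenyl}{3-[(3,5-dimethoxyphenyl)(hydrazinylidene)methyl]-5-methoxy-4-[(4-methoxybenzyl)oxy]phenyl}methanone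
Conditions: N2H4·H2O (3 equiv), AcOH (cat.), EtOH, 70 °C
Reagents that add atoms: hydrazine NN
Why: acid-catalysed hydrazone condensation, expected to be selective for the carbonyl with a single ortho substituent, because the other carbonyl is shielded on both ortho positions of ring A (Br and OCH2Ar) and twisted out of reach under these mild conditions.

Step 9
Reactants: 14 mono-hydrazone
Product: 16 {2-bromo-4-methoxy-6-[(4-methoxybenzyl)oxy]phenyl}[(2S,3R)-3-(3,5-dimethoxyphenyl)-7-methoxy-2-(4-methoxyphenyl)-2,3-dihydro-1-benzofuran-5-yl]methanone (2,3-cis ring D), via diazo ketone 15 (not isolated)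
Conditions: MnO2, MeCN, 0 °C; then Rh2(R-PTAD)4 (1 mol%), 0 °C to rt
Reagents that add atoms: none
Why: known enantioselective intramolecular C–H insertion of a diaryl rhodium carbene into the ortho ArO–CH2Ar bond, closing ring D; C3 (R) should be set by the catalyst and C2 (S) falls cis through the insertion transition state, while the hindered ketone and the remote second benzyl ether are spectators.

Step 10
Reactants: 16 cis ring D ketone
Product: 17 (2S,3R)-5-[{2-bromo-4-methoxy-6-[(4-methoxybenzyl)oxy]phenyl}(hydrazinylidene)methyl]-3-(3,5-dimethoxyphenyl)-7-methoxy-2-(4-methoxyphenyl)-2,3-dihydro-1-benzofuran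
Conditions: N2H4 (anhydrous, excess), AcOH (cat.), n-BuOH, 120 °C, sealed tube
Reagents that add atoms: hydrazine NN
Why: hydrazone condensation under the forcing conditions that diaryl ketones with two ortho substituents require, with excess hydrazine to suppress azine formation; neither ring D centre is acidic enough to be disturbed, and a C2 epimer would converge in step 12 anyway.

Step 11
Reactants: 17 hydrazone of the hindered ketone
Product: 19 (2S,3R)-5-[(2R,3S)-4-bromo-6-methoxy-2-(4-methoxyphenyl)-2,3-dihydro-1-benzofuran-3-yl]-3-(3,5-dimethoxyphenyl)-7-methoxy-2-(4-methoxyphenyl)-2,3-dihydro-1-benzofuran (cis,cis), via diaryldiazomethane 18 (not isolated)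
Conditions: MnO2, MeCN, 0 °C; then Rh2(S-PTAD)4 (2 mol%), 0 °C to rt
Reagents that add atoms: none
Why: MnO2 dehydrogenates the hydrazone to diaryldiazomethane 18, the dirhodium tetracarboxylate takes up the diazo carbon and expels N2, and the resulting rhodium carbene with two aryl donors abstracts hydride from the ortho ArO–CH2Ar group and collapses to the C2–C3 bond in one asynchronous insertion event. The closest known reaction type is the enantioselective intramolecular C–H insertion of diaryl rhodium carbenes, made from hydrazones with MnO2, into benzylic ether C–H bonds to give cis-2,3-diaryl-2,3-dihydrobenzofurans. Ring B (O1, C2, C3, C3a, C7a) closes by 1,5 insertion, the carbene carbon becoming C3 and the ether CH2 becoming C2. C3 (S) should be set by the chiral pocket of Rh2(S-PTAD)4, the mirror image of the catalyst used for ring D, and C2 (R, cis to C3) by the insertion transition state, which is known to deliver the 2,3-cis ring and is corrected to trans in step 12. The step needs three selectivities: site selectivity is secured because the ether CH2 on ring A is the only C–H bond in 1,5 relation to the carbene carbon; chemoselectivity is secured because no alkene is present (Br stands in for the styryl arm) and a carbene with two aryl donors is mild; face selectivity rests on the catalyst, which the ring D centres, meta across ring C, are too remote to oppose.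

Step 12
Reactants: 19 cis,cis hexamethyl ether bromide
Product: 20 (2R,3R)-5-[(2S,3S)-4-bromo-6-hydroxy-2-(4-hydroxyphenyl)-2,3-dihydro-1-benzofuran-3-yl]-3-(3,5-dihydroxyphenyl)-2-(4-hydroxyphenyl)-2,3-dihydro-1-benzofuran-7-ol (trans,trans)
Conditions: BBr3 (excess), CH2Cl2, −78 °C to rt; then H2O
Reagents that add atoms: none
Why: BBr3 cleaves all six aryl methyl ethers and reversibly ionises each O1–C2 bond to a para-oxybenzylic cation, so both C2 centres should settle in the thermodynamically preferred trans arrangement (C2 of ring B to S, C2 of ring D to R), while the C3 methines cannot ionise and keep their configuration.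

Step 13
Reactants: 20 trans,trans hexaphenol bromide
Product: 21 hexakis(tert-butyldimethylsilyl) ether of 20
Conditions: TBSCl, imidazole, DMF, rt to 40 °C
Reagents that add atoms: tert-butyldimethylsilyl chloride CC(C)(C)[Si](C)(C)Cl
Why: imidazole-promoted silylation of all six phenols, which gives a lipophilic, non-acidic partner for the cross-coupling and touches no stereocentre.

Step 14
Reactants: 22 4-hydroxybenzaldehyde
Product: 23 4-[(tert-butyldimethylsilyl)oxy]benzaldehyde
Conditions: TBSCl, imidazole, CH2Cl2, rt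
Reagents that add atoms: tert-butyldimethylsilyl chloride CC(C)(C)[Si](C)(C)Cl
Why: standard phenol silylation, which removes the acidic proton before the organolithium step and matches the protecting groups of 21.

Step 15
Reactants: 23 4-[(tert-butyldimethylsilyl)oxy]benzaldehyde
Product: 24 tert-butyl[4-(2,2-dibromoethenyl)phenoxy]dimethylsilane
Conditions: CBr4, PPh3, CH2Cl2, 0 °C
Reagents that add atoms: tetrabromomethane BrC(Br)(Br)Br
Why: first stage of the Corey–Fuchs alkyne synthesis, a Wittig-type olefination of the aldehyde with the dibromomethylene ylide formed in the flask.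

Step 16
Reactants: 24 tert-butyl[4-(2,2-dibromoethenyl)phenoxy]dimethylsilane
Product: 26 tert-butyl(4-ethynylphenoxy)dimethylsilane, via lithium acetylide 25 (not isolated)
Conditions: n-BuLi (2.1 equiv), THF, −78 to 0 °C; then H2O
Reagents that add atoms: none
Why: second stage of the Corey–Fuchs sequence, bromine–lithium exchange followed by Fritsch–Buttenberg–Wiechell rearrangement to the acetylide, which water protonates; the aryl silyl ether tolerates n-BuLi at low temperature.

Step 17
Reactants: 26 tert-butyl(4-ethynylphenoxy)dimethylsilane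
Product: 27 (Z)-tert-butyldimethyl{4-[2-(4,4,5,5-tetramethyl-1,3,2-dioxaborolan-2-yl)ethenyl]phenoxy}silane
Conditions: HBpin, [Rh(cod)Cl]2 (1.5 mol%), P(i-Pr)3 (6 mol%), Et3N, cyclohexane, rt
Reagents that add atoms: pinacolborane CC1(C)OBOC1(C)C
Why: rhodium-catalysed formal trans-hydroboration of a terminal alkyne, which runs through a rhodium vinylidene so that boron ends up at the terminal carbon cis to the aryl group, setting the Z alkene.

Step 18
Reactants: 21 hexasilyl ether bromide; 27 Z-alkenyl pinacol boronate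
Product: 28 heptakis(tert-butyldimethylsilyl) ether of the target
Conditions: Pd(OAc)2 (5 mol%), SPhos (10 mol%), K3PO4, toluene/H2O, 70 °C, degassed
Reagents that add atoms: none
Why: Suzuki–Miyaura coupling, in which the bulky electron-rich biaryl phosphine promotes oxidative addition of the hindered, electron-rich aryl bromide to zerovalent palladium and the alkenyl group transfers with retention, so the Z geometry should be carried over; any aryl silyl ether lost to the base is harmless because step 19 removes them all.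

Step 19
Reactants: 28 heptasilyl ether
Product: 29 (2R,3R)-3-(3,5-dihydroxyphenyl)-5-{(2S,3S)-6-hydroxy-2-(4-hydroxyphenyl)-4-[(Z)-2-(4-hydroxyphenyl)ethenyl]-2,3-dihydro-1-benzofuran-3-yl}-2-(4-hydroxyphenyl)-2,3-dihydro-1-benzofuran-7-ol (target CNP0172909.2)
Conditions: TBAF, AcOH, THF, 0 °C to rt, argon, dark
Reagents that add atoms: none
Why: fluoride-mediated cleavage of the seven aryl silyl ethers, buffered with acetic acid and run without oxygen or light, so that neither acid-labile benzylic ethers, nor the Z alkene, nor the oxidisable phenols are put at risk.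

Compound list
1 | 5-bromo-2-hydroxy-3-methoxybenzaldehyde | O=Cc1cc(Br)cc(OC)c1O | starting material
2 | 4-methoxybenzyl chloride | COc1ccc(CCl)cc1 | starting material
3 | 5-bromo-3-methoxy-2-[(4-methoxybenzyl)oxy]benzaldehyde | COc1ccc(COc2c(OC)cc(Br)cc2C=O)cc1 | intermediate
4 | 1-bromo-3,5-dimethoxybenzene | COc1cc(Br)cc(OC)c1 | starting material
5 | 3,5-dimethoxyphenylmagnesium bromide | COc1cc(OC)cc([Mg]Br)c1 | intermediate (not isolated)
6 | rac-{5-bromo-3-methoxy-2-[(4-methoxybenzyl)oxy]phenyl}(3,5-dimethoxyphenyl)methanol | COc1ccc(COc2c(OC)cc(Br)cc2C(O)c2cc(OC)cc(OC)c2)cc1 | intermediate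
7 | N-(2-bromo-4,6-dimethoxybenzylidene)-N-methylmethanaminium chloride | C[N+](C)=Cc1c(Br)cc(OC)cc1OC.[Cl-] | intermediate (not isolated)
8 | 2-bromo-4,6-dimethoxybenzaldehyde | O=Cc1c(Br)cc(OC)cc1OC | intermediate
9 | 2-bromo-6-hydroxy-4-methoxybenzaldehyde | O=Cc1c(Br)cc(OC)cc1O | intermediate
10 | 2-bromo-4-methoxy-6-[(4-methoxybenzyl)oxy]benzaldehyde | O=Cc1c(Br)cc(OC)cc1OCc1ccc(OC)cc1 | intermediate
11 | sodium alkoxide of 6 carrying lithium in place of bromine | COc1ccc(COc2c(OC)cc([Li])cc2C([O-])c2cc(OC)cc(OC)c2)cc1.[Na+] | intermediate (not isolated)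
12 | {2-bromo-4-methoxy-6-[(4-methoxybenzyl)oxy]phenyl}{3-[(3,5-dimethoxyphenyl)(hydroxy)methyl]-5-methoxy-4-[(4-methoxybenzyl)oxy]phenyl}methanol, mixture of diastereomers | COc1ccc(COc2c(OC)cc(C(O)c3c(Br)cc(OC)cc3OCc3ccc(OC)cc3)cc2C(O)c2cc(OC)cc(OC)c2)cc1 | intermediate
13 | {2-bromo-4-methoxy-6-[(4-methoxybenzyl)oxy]phenyl}{3-(3,5-dimethoxybenzoyl)-5-methoxy-4-[(4-methoxybenzyl)oxy]phenyl}methanone | COc1ccc(COc2c(OC)cc(C(=O)c3c(Br)cc(OC)cc3OCc3ccc(OC)cc3)cc2C(=O)c2cc(OC)cc(OC)c2)cc1 | intermediate
14 | mono-hydrazone of 13 at the 3,5-dimethoxybenzoyl carbon (C=N geometry not defined) | COc1ccc(COc2c(OC)cc(C(=O)c3c(Br)cc(OC)cc3OCc3ccc(OC)cc3)cc2C(=NN)c2cc(OC)cc(OC)c2)cc1 | intermediate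
15 | {2-bromo-4-methoxy-6-[(4-methoxybenzyl)oxy]phenyl}{3-[diazo(3,5-dimethoxyphenyl)methyl]-5-methoxy-4-[(4-methoxybenzyl)oxy]phenyl}methanone | COc1ccc(COc2c(OC)cc(C(=O)c3c(Br)cc(OC)cc3OCc3ccc(OC)cc3)cc2C(=[N+]=[N-])c2cc(OC)cc(OC)c2)cc1 | intermediate (not isolated)
16 | {2-bromo-4-methoxy-6-[(4-methoxybenzyl)oxy]phenyl}[(2S,3R)-3-(3,5-dimethoxyphenyl)-7-methoxy-2-(4-methoxyphenyl)-2,3-dihydro-1-benzofuran-5-yl]methanone, ring D cis | O=C(c1c(Br)cc(OC)cc1OCc1ccc(OC)cc1)c1cc(OC)c2c(c1)[C@@H](c1cc(OC)cc(OC)c1)[C@@H](c1ccc(OC)cc1)O2 | intermediate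
17 | hydrazone of 16 at the ring A ketone (C=N geometry not defined), ring D (2S,3R) cis | NN=C(c1c(Br)cc(OC)cc1OCc1ccc(OC)cc1)c1cc(OC)c2c(c1)[C@@H](c1cc(OC)cc(OC)c1)[C@@H](c1ccc(OC)cc1)O2 | intermediate
18 | diaryldiazomethane from 17, ring D (2S,3R) cis | [N-]=[N+]=C(c1c(Br)cc(OC)cc1OCc1ccc(OC)cc1)c1cc(OC)c2c(c1)[C@@H](c1cc(OC)cc(OC)c1)[C@@H](c1ccc(OC)cc1)O2 | intermediate (not isolated)
19 | (2S,3R)-5-[(2R,3S)-4-bromo-6-methoxy-2-(4-methoxyphenyl)-2,3-dihydro-1-benzofuran-3-yl]-3-(3,5-dimethoxyphenyl)-7-methoxy-2-(4-methoxyphenyl)-2,3-dihydro-1-benzofuran, cis in rings B and D | Brc1cc(OC)cc2c1[C@H](c1cc(OC)c3c(c1)[C@@H](c1cc(OC)cc(OC)c1)[C@@H](c1ccc(OC)cc1)O3)[C@H](c1ccc(OC)cc1)O2 | intermediate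
20 | (2R,3R)-5-[(2S,3S)-4-bromo-6-hydroxy-2-(4-hydroxyphenyl)-2,3-dihydro-1-benzofuran-3-yl]-3-(3,5-dihydroxyphenyl)-2-(4-hydroxyphenyl)-2,3-dihydro-1-benzofuran-7-ol, trans in rings B and D | Brc1cc(O)cc2c1[C@H](c1cc(O)c3c(c1)[C@@H](c1cc(O)cc(O)c1)[C@H](c1ccc(O)cc1)O3)[C@@H](c1ccc(O)cc1)O2 | intermediate
21 | hexakis(tert-butyldimethylsilyl) ether of 20, ring B (2S,3S), ring D (2R,3R) | Brc1cc(O[Si](C)(C)C(C)(C)C)cc2c1[C@H](c1cc(O[Si](C)(C)C(C)(C)C)c3c(c1)[C@@H](c1cc(O[Si](C)(C)C(C)(C)C)cc(O[Si](C)(C)C(C)(C)C)c1)[C@H](c1ccc(O[Si](C)(C)C(C)(C)C)cc1)O3)[C@@H](c1ccc(O[Si](C)(C)C(C)(C)C)cc1)O2 | intermediate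
22 | 4-hydroxybenzaldehyde | O=Cc1ccc(O)cc1 | starting material
23 | 4-[(tert-butyldimethylsilyl)oxy]benzaldehyde | CC(C)(C)[Si](C)(C)Oc1ccc(C=O)cc1 | intermediate
24 | tert-butyl[4-(2,2-dibromoethenyl)phenoxy]dimethylsilane | CC(C)(C)[Si](C)(C)Oc1ccc(C=C(Br)Br)cc1 | intermediate
25 | lithium {4-[(tert-butyldimethylsilyl)oxy]phenyl}acetylide | [Li]C#Cc1ccc(O[Si](C)(C)C(C)(C)C)cc1 | intermediate (not isolated)
26 | tert-butyl(4-ethynylphenoxy)dimethylsilane | C#Cc1ccc(O[Si](C)(C)C(C)(C)C)cc1 | intermediate
27 | (Z)-tert-butyldimethyl{4-[2-(4,4,5,5-tetramethyl-1,3,2-dioxaborolan-2-yl)ethenyl]phenoxy}silane | CC(C)(C)[Si](C)(C)Oc1ccc(/C=C\B2OC(C)(C)C(C)(C)O2)cc1 | intermediate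
28 | heptakis(tert-butyldimethylsilyl) ether of the target, Z alkene, ring B (2S,3S), ring D (2R,3R) | CC(C)(C)[Si](C)(C)Oc1ccc(/C=C\c2cc(O[Si](C)(C)C(C)(C)C)cc3c2[C@H](c2cc(O[Si](C)(C)C(C)(C)C)c4c(c2)[C@@H](c2cc(O[Si](C)(C)C(C)(C)C)cc(O[Si](C)(C)C(C)(C)C)c2)[C@H](c2ccc(O[Si](C)(C)C(C)(C)C)cc2)O4)[C@@H](c2ccc(O[Si](C)(C)C(C)(C)C)cc2)O3)cc1 | intermediate
29 | (2R,3R)-3-(3,5-dihydroxyphenyl)-5-{(2S,3S)-6-hydroxy-2-(4-hydroxyphenyl)-4-[(Z)-2-(4-hydroxyphenyl)ethenyl]-2,3-dihydro-1-benzofuran-3-yl}-2-(4-hydroxyphenyl)-2,3-dihydro-1-benzofuran-7-ol | Oc1ccc(/C=C\c2cc(O)cc3c2[C@H](c2cc(O)c4c(c2)[C@@H](c2cc(O)cc(O)c2)[C@H](c2ccc(O)cc2)O4)[C@@H](c2ccc(O)cc2)O3)cc1 | target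

Total step count: 19.
Longest linear sequence: 13 steps (steps 3, 4, 5, 6, 7, 8, 9, 10, 11, 12, 13, 18, 19, from 1-bromo-3,5-dimethoxybenzene 4 to target 29).

Steps most likely to fail

Step 11. What may go wrong: the diazo carbon, flanked by Br and the benzyloxy group on ring A, may be taken up only slowly by the bulky dirhodium catalyst, so that an uncatalysed background reaction erodes facial control at C3 of ring B. Fallback: stereocontrol is moved from the catalyst to the resident ring D centres. Setting out from hydrazone 17, diazo compound 18 is made with MnO2 as before, filtered and irradiated without any metal (450 nm LEDs, degassed benzene, rt). The free diarylcarbene abstracts the ether hydrogen through a six-membered transition state and the resulting 1,5-biradical recombines, closing ring B without facial preference to give the ring B stereoisomer mixture of the hexamethyl ether bromide F1. Treatment with BBr3 as in step 12 then equilibrates C2 in both rings and should leave 20 together with the ring B (2R,3R) diastereomer of the hexaphenol bromide F2. Because ring D is enantiopure, the two are diastereomers and would be separated by preparative HPLC; the route is rejoined at 20, at the cost of about half the material.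

Step 10. What may go wrong: the twisted carbonyl with two ortho substituents may not condense, or may convert so slowly that prolonged heating with hydrazine causes decomposition. Fallback: condensation at C=O is replaced by transimination at C=N. Setting out from ketone 16, NH3 and TiCl4 (toluene, 0 °C to rt) should give the N–H ketimine of the ring A ketone F3. Its C=N bond exchanges with N2H4·H2O in EtOH at rt with loss of ammonia, giving hydrazone 17, where the route is rejoined.

Step 18. What may go wrong: oxidative addition and transmetalation at the bromide next to the crowded C3 of ring B may be slow, so that protodeboronation and Z to E isomerisation of the alkenylboronate win. Fallback: the geometry is set after the C–C bond is made. Setting out from bromide 21 and alkyne 26, a copper-free Sonogashira coupling (PdCl2(MeCN)2, XPhos, Cs2CO3, MeCN, 80 °C) should give the heptasilylated diaryl alkyne F4. Semi-hydrogenation (H2, Pd/CaCO3 poisoned with Pb(OAc)2, quinoline, EtOAc, rt) then delivers the Z alkene 28, where the route is rejoined.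

Further compounds
F1 | step 11 | ring B stereoisomer mixture of the hexamethyl ether bromide (ring D 2S,3R cis, C2 and C3 of ring B undefined) | Brc1cc(OC)cc2c1C(c1cc(OC)c3c(c1)[C@@H](c1cc(OC)cc(OC)c1)[C@@H](c1ccc(OC)cc1)O3)C(c1ccc(OC)cc1)O2
F2 | step 11 | ring B (2R,3R) diastereomer of the hexaphenol bromide, (2R,3R)-5-[(2R,3R)-4-bromo-6-hydroxy-2-(4-hydroxyphenyl)-2,3-dihydro-1-benzofuran-3-yl]-3-(3,5-dihydroxyphenyl)-2-(4-hydroxyphenyl)-2,3-dihydro-1-benzofuran-7-ol | Brc1cc(O)cc2c1[C@@H](c1cc(O)c3c(c1)[C@@H](c1cc(O)cc(O)c1)[C@H](c1ccc(O)cc1)O3)[C@H](c1ccc(O)cc1)O2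
F3 | step 10 | N–H ketimine of the ring A ketone of 16, ring D (2S,3R) cis | N=C(c1c(Br)cc(OC)cc1OCc1ccc(OC)cc1)c1cc(OC)c2c(c1)[C@@H](c1cc(OC)cc(OC)c1)[C@@H](c1ccc(OC)cc1)O2
F4 | step 18 | heptasilylated diaryl alkyne, ring B (2S,3S), ring D (2R,3R) | CC(C)(C)[Si](C)(C)Oc1ccc(C#Cc2cc(O[Si](C)(C)C(C)(C)C)cc3c2[C@H](c2cc(O[Si](C)(C)C(C)(C)C)c4c(c2)[C@@H](c2cc(O[Si](C)(C)C(C)(C)C)cc(O[Si](C)(C)C(C)(C)C)c2)[C@H](c2ccc(O[Si](C)(C)C(C)(C)C)cc2)O4)[C@@H](c2ccc(O[Si](C)(C)C(C)(C)C)cc2)O3)cc1
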